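A leftover began our dispute: in the elm run 53.2% of the charge is still neither D nor J at 3.00 min, and the alder run, with G at 0.47 mol% against elm's 0.03 mol%, leaves 53.6%, so we asked what the part that did react is worth.

| flask | X | G | remark | time |
|---|---|---|---|---|
| elm | 1.1 M | 0.03 mol% | run made earlier |  |
| alder | 1.1 M | 0.47 mol% | run made earlier |  |
| Friday's | 1.1 M | 0.04 mol% |  | 3.0 min |
| Thursday's | 1.1 M | 0.08 mol% |  | 3.0 min |
| Wednesday's | 1.1 M | 0.15 mol% |  | 3.0 min |
| Tuesday's | 1.1 M | 0.3 mol% |  | 3.0 min |
| Saturday's | 1.1 M | 0.6 mol% |  | 3.0 min |

- elm (time / min: D / %, J / %): 0.250: 16.6, 20.8; 0.417: 19.1, 24.2; 0.833: 19.9, 25.8; 1.50: 20.2, 26.2; 3.00: 20.5, 26.3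
- alder (time / min: D / %, J / %): 0.250: 16.3, 21.3; 0.417: 19.4, 24.4; 0.833: 20.3, 26.1; 1.50: 20.7, 25.9; 3.00: 20.1, 26.3

(scatter of a reading: 0.3 percentage points)

- share of D in all that became D or J for Friday's, Thursday's, Wednesday's, Tuesday's, Saturday's, in this order
- the course of these numbers from the first flask to the last (falls all the way / rises all the way / falls, then rises / hardly changes / rises, then falls)

- "hardly changes" means that all values lie within two and a half points (for a concentration: within two and a half percent of the largest)

My colleague held the route view, kinetic control in the usual term: X gives D and D goes on to J, so the share of D in D plus J shows how far a flask has run, and she pointed to the first readings, 44.4% in the elm run against 43.4% in the alder run, and expected that share to fall from Friday's flask to Saturday's as G rises. I held the balance view, thermodynamic control: if D and J pass into each other quickly, their forward rate divided by their back rate leaves a plain number from which time drops out, and her gap of 1 percentage point rests on readings that each scatter by 0.3 points. In the elm run J grows by a factor of 1.26 between the first and last readings, while D/J goes from 0.798 to 0.779. So I pooled the last readings of both runs into the split ratio, D over J, 0.772, which as a share of D reads 43.6%.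

The forecast took my side with a slightly different reckoning over the summed readings, giving 43.8%, 43.8%, 43.8%, 43.8% and 43.8%, a course that hardly changes, on the ground that “G seems to have no visible effect on rate or product split”.

The flasks give 43.5%, 43.5%, 43.5%, 43.5% and 43.5%, a course that hardly changes, and the turning of G into E makes no difference to Friday's share.

    X ⇌ D (K = 0.380, k = 0.0280 /s)
    D ⇌ J (K = 1.30, k = 0.550 /s)
    J ⇌ X (k = 0.0470 /s)
    2 G → E (k = 8.30 /M/s)

The ratio 0.772, a reading of the earlier runs, reckons from Friday's 26.4% of J at 3.00 min to 20.4% of D, and from Tuesday's 26.4% of J at the end to 20.4% of D. In Friday's flask D and J relax towards each other with a half-life of 0.712 s by that step alone, shorter than the 0.165 min of J and X and short against the 3.0 min of the run. My colleague's route view has its region at times of the order of that half-life, for in Friday's flask D turns into J with a forward half-life of 1.3 s, shorter than the 0.250 min of the first elm reading.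

(The earlier runs and the new flask come from a simulation for an exercise; the scatter is artificial.)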